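**Plan**

- Ring numbering used throughout: O1, C2 (CH3), C3 (CHO), C4 (CH2CO2R), C5 (CO2Me)=C6H. The retrosynthesis first exchanges the side-chain ester (hydroxytyrosol for methanol). It then cuts two ring bonds at once, O1–C2 and C3–C4, to give (E)-crotonaldehyde (CH3, C2, C3, CHO) and the enol of dimethyl 2-formylglutaconate (O1, C6, C5, C4 and both ester carbons). The last cut, C5–C6, leads back to dimethyl glutaconate.
- Forward: C-formylation of dimethyl glutaconate, then one amine-catalysed oxa-Michael/Michael [3+3] annulation that builds the dihydropyran, then a lipase attaches unprotected hydroxytyrosol to the only aliphatic ester.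
- Stereochemistry: C2 is set by the catalyst (iminium face). C3 and C4 are relayed in the same event by the enamine face and a chair closure with all three substituents equatorial. No stereocentre is bought.
- Enabling feature: the vinylogous carbonate O1–C6H=C5(CO2Me) of the ring. Opened at O1 it is an enol OH about as acidic as a phenol. Its C5=C6 bond holds O1 and C4 in a cis-1,3 relationship, with C4 as the β-carbon of an enoate, so one enal can bridge O1 and C4 through C2–C3.
- The annulation also turns the conjugated distal ester into an isolated CH2CO2Me, which lets an enzyme tell the two methyl esters apart. No protecting groups are used.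

Key step: step 2

Remark: read from the SMILES, the target is (2S,3R,4R) in this numbering (CH3/CHO trans, CHO/CH2CO2R trans). Commercial (E)-crotonaldehyde and (E)-dimethyl glutaconate are assumed.

**Step 1**
Reactants: 1 dimethyl (2E)-pent-2-enedioate (dimethyl glutaconate)
Product: 3 dimethyl (2E,4Z)-4-(hydroxymethylidene)pent-2-enedioate, via sodium enolate 2 (not isolated)
Conditions: HCO2Me (5 equiv), NaOMe (1.1 equiv), THF, 0 °C to rt; then cold 1 M HCl, EtOAc; crude 3 used at once
Reagents that add atoms: methyl formate, COC=O
Why: Crossed Claisen condensation (C-formylation) of the symmetrical glutaconate dienolate at its α-carbon, driven by deprotonation of the product to the stabilised enolate 2; no stereocentre is formed and the enol geometry can adjust later.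

**Step 2**
Reactants: 3 dimethyl (2E,4Z)-4-(hydroxymethylidene)pent-2-enedioate; 4 (E)-but-2-enal (crotonaldehyde, 1.5 equiv)
Product: 6 methyl (2S,3R,4R)-3-formyl-4-(2-methoxy-2-oxoethyl)-2-methyl-3,4-dihydro-2H-pyran-5-carboxylate, via oxa-Michael adduct 5 (not isolated)
Conditions: (R)-α,α-diphenylprolinol trimethylsilyl ether (20 mol %), PhCO2H (20 mol %), toluene, 0 °C to rt
Reagents that add atoms: none
Why: Proposed new method: the amine and 4 form an (E)-iminium ion, the enol oxygen of 3 adds reversibly to its β-carbon from the face away from the CPh2(OTMS) group, and the resulting enamine adds through the same open face to C4, the β-carbon of the (E)-enoate, before hydrolysis frees 6 and the catalyst. The closest known reaction type is the diarylprolinol silyl ether catalysed oxa-Michael/Michael cascade of 2-(2-nitrovinyl)phenols with enals to 2,3,4-trisubstituted chromans, and intramolecular enamine addition to an enoate is known from amine-catalysed double Michael reactions; what is new is an acyclic α-formyl ester enol in the place of the phenol. The dihydropyran closes at C3–C4 in a 6-exo-trig Michael addition, with the O1–C6=C5 enol ether, formed one event earlier, as the tether. C2 (S) is set by the catalyst in the oxa-Michael event; C3 (R) is set by the shielded enamine, which is matched with the chair and is also the stable epimer next to the aldehyde; C4 (R) is set by the chair-like closure with the C2 methyl group and both reacting π-systems equatorial. The step needs O- over C-alkylation of the ambident enol and closure from the (4E) enol ether only; the carbon terminus of the enol is fully substituted, the C–O addition is reversible, and only the (4E) O-adduct can reach the irreversible C–C bond formation, so unproductive adducts should drain back.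

**Step 3**
Reactants: 6 methyl (2S,3R,4R)-3-formyl-4-(2-methoxy-2-oxoethyl)-2-methyl-3,4-dihydro-2H-pyran-5-carboxylate; 7 4-(2-hydroxyethyl)benzene-1,2-diol (hydroxytyrosol, 2 equiv)
Product: 8 methyl (2S,3R,4R)-4-{2-[2-(3,4-dihydroxyphenyl)ethoxy]-2-oxoethyl}-3-formyl-2-methyl-3,4-dihydro-2H-pyran-5-carboxylate
Conditions: immobilised Candida antarctica lipase B (Novozym 435), 4 Å MS, 2-methyl-2-butanol, Ar, 45 °C
Reagents that add atoms: none
Why: Lipase (serine hydrolase) transesterification, in which the acyl-enzyme should form only from the unhindered, non-conjugated CH2CO2Me (the ring ester is a push-pull ester on a fully substituted sp2 carbon) and be taken up only by the primary alcohol of 7, not by its phenols, with methanol removed by the sieves; no stereocentre is touched.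

**Compound list**

1 | dimethyl (2E)-pent-2-enedioate (dimethyl glutaconate) | COC(=O)/C=C/CC(=O)OC | starting material
2 | sodium (1Z,3E)-5-methoxy-2-(methoxycarbonyl)-5-oxopenta-1,3-dien-1-olate (sodium enolate of 3) | COC(=O)/C=C/C(=C/[O-])C(=O)OC.[Na+] | intermediate
3 | dimethyl (2E,4Z)-4-(hydroxymethylidene)pent-2-enedioate (enol form of dimethyl 2-formylglutaconate) | COC(=O)/C=C/C(=C/O)C(=O)OC | intermediate
4 | (E)-but-2-enal (crotonaldehyde) | C/C=C/C=O | starting material
5 | dimethyl (2E,4E)-4-({[(2S)-4-oxobutan-2-yl]oxy}methylidene)pent-2-enedioate | COC(=O)/C=C/C(=C\O[C@@H](C)CC=O)C(=O)OC | intermediate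
6 | methyl (2S,3R,4R)-3-formyl-4-(2-methoxy-2-oxoethyl)-2-methyl-3,4-dihydro-2H-pyran-5-carboxylate | COC(=O)C1=CO[C@@H](C)[C@H](C=O)[C@H]1CC(=O)OC | intermediate
7 | 4-(2-hydroxyethyl)benzene-1,2-diol (hydroxytyrosol) | OCCc1ccc(O)c(O)c1 | starting material
8 | methyl (2S,3R,4R)-4-{2-[2-(3,4-dihydroxyphenyl)ethoxy]-2-oxoethyl}-3-formyl-2-methyl-3,4-dihydro-2H-pyran-5-carboxylate | COC(=O)C1=CO[C@@H](C)[C@H](C=O)[C@H]1CC(=O)OCCc1ccc(O)c(O)c1 | target

Total step count: 3
Longest linear sequence: 3 steps (1 → 3 → 6 → 8)

**Steps most likely to fail**

Step 2 (Proposed new method). The ambident enol may be alkylated at carbon (C5 or the vinylogous carbon next to the distal ester) instead of oxygen. The secondary amine may be captured by the hydroxymethylidene carbon as a vinylogous carbamate, which stops turnover. Poor facial selectivity at the enoate in the ring closure would lower the diastereomer ratio. The fallback makes the C–O bond stoichiometrically from the chiral pool and uses only known reaction types. It sets out from 3. Mitsunobu O-alkylation of the acidic enol with commercial (R)-pent-4-en-2-ol (PPh3, DIAD, THF, 0 °C, inversion at carbon) should give dimethyl (2E,4E)-4-({[(2S)-pent-4-en-2-yl]oxy}methylidene)pent-2-enedioate F1. Any (4Z) isomer should be equilibrated to the more stable (4E) β-alkoxyacrylate with a trace of acid. Lemieux–Johnson cleavage of the terminal alkene (cat. OsO4, NaIO4, 2,6-lutidine, dioxane/H2O), which should spare the two electron-poor alkenes, would give aldehyde 5 as an isolated compound with C2 already fixed. Its ring closure by intramolecular enamine Michael addition onto the enoate ((R)-α,α-diphenylprolinol trimethylsilyl ether, PhCO2H, toluene), with no free enol left to capture the amine, comes back to the route at 6.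

Step 3. The lipase may form the acyl-enzyme too slowly from this β-branched acyl donor, or the exchange may stall at the transesterification equilibrium. The fallback separates cleavage and coupling and uses no enzyme. It sets out from 6. Selective hydrolysis of the aliphatic methyl ester with Me3SnOH (1,2-dichloroethane, 70 °C; 1 M HCl work-up) should give [(2S,3R,4R)-3-formyl-5-(methoxycarbonyl)-2-methyl-3,4-dihydro-2H-pyran-4-yl]acetic acid F2, the deactivated vinylogous carbonate ester being left alone. Mitsunobu esterification of F2 with unprotected 7 (PPh3, DIAD, THF, 0 °C), in which the carboxylic acid and not a phenol should act as the nucleophile towards the activated primary alcohol, comes back to the route at 8.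

Step 1. The glutaconate anion may undergo Michael self-condensation before it is formylated, and the formyl ester may lactonise or oligomerise on acidification. The fallback avoids the strongly basic enolate. It sets out from 1. Condensation with N,N-dimethylformamide dimethyl acetal (toluene, rt to 50 °C) at the doubly activated CH2 should give dimethyl (2E,4E)-4-[(dimethylamino)methylidene]pent-2-enedioate F3, a stable push-pull diene that can be purified. Mild hydrolysis of the enamine (1 M HCl, THF, 0 °C to rt) then comes back to the route at 3.

**Further compounds**

F1 | step 2 | dimethyl (2E,4E)-4-({[(2S)-pent-4-en-2-yl]oxy}methylidene)pent-2-enedioate | COC(=O)/C=C/C(=C\O[C@@H](C)CC=C)C(=O)OC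
F2 | step 3 | [(2S,3R,4R)-3-formyl-5-(methoxycarbonyl)-2-methyl-3,4-dihydro-2H-pyran-4-yl]acetic acid | COC(=O)C1=CO[C@@H](C)[C@H](C=O)[C@H]1CC(=O)O
F3 | step 1 | dimethyl (2E,4E)-4-[(dimethylamino)methylidene]pent-2-enedioate | COC(=O)/C=C/C(=C\N(C)C)C(=O)OC
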